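The benzene ring of each dihydrobenzofuran (C3a, C4, C5, C6, C7, C7a) carries oxygen on C6 and C7a, the tetrahydrofuran on C4 and C3 on C3a, the pattern that an alkynyl ketone and a 1,3-dioxygenated diene deliver. Both rings are therefore built late and together: a double Diels–Alder benzannulation of an enantiopure 2,5-cis-3,4-trans tetrahydrofuran-3,4-diyl bis(aryl ynone) with 1-methoxy-1,3-bis(trimethylsilyloxy)butadiene forms C4–C5 and C3a–C7a of each ring and, after aromatisation, leaves two 4-aroylresorcinols. Their ketone carbons become C3; a reagent-controlled sulfur-ylide [4+1] annulation then closes both furan rings, and hydrogenolysis frees the ten phenols.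

Key step: step 8

Remark 1: all phenols are carried as benzyl ethers so that the last step is a neutral hydrogenolysis; Lewis-acid ether cleavage would ionise the p-oxybenzylic C–O bonds at C2 and C5 of the tetrahydrofuran, whose 2,5-cis arrangement is not the thermodynamic one.
Remark 2 (step 2): the menthyl esters are not expected to control the face of the fumarate strongly; they make the two 2,5-cis-3,4-trans adducts diastereomers, and the (2S,3R,4R,5R) adduct, identified by X-ray analysis, is carried on.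
Remark 3 (stoichiometry): the core has two arms, so steps 7, 8 and 13 each consume two molecules of the second reactant (14, 18 and 25), one per arm; the second molecule is entered under "Reagents that add atoms".
Remark 4: diene 18 is taken as a purchased, moisture-sensitive reagent and is distilled before use.
Assumption (step 13): the (1R,4R,5R) sulfide is taken to be the enantiomer whose benzylide gives the (2S) configuration; a model annulation on a simple o-hydroxybenzhydryl sulfone settles the sense, and the (1S,4S,5S) sulfide would otherwise be used with no other change.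

Step 1
Reactants: 1 4-(benzyloxy)benzyl chloride; 2 4-(benzyloxy)benzaldehyde
Product: 5 trans-2,3-bis[4-(benzyloxy)phenyl]oxirane (racemic), via sulfonium chloride 3 (not isolated), via sulfonium ylide 4 (not isolated)
Conditions: tetrahydrothiophene, MeCN, rt; then 2, KOH (powder), MeCN, 0 °C to rt
Reagents that add atoms: none
Why: Corey–Chaykovsky epoxidation with a semi-stabilised benzylsulfonium ylide should give mainly the trans oxirane through reversible betaine formation; its racemic configuration is of no consequence because both oxirane carbons become the termini of a planar ylide in step 2.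

Step 2
Reactants: 5 trans-2,3-bis[4-(benzyloxy)phenyl]oxirane; 6 bis[(1R,2S,5R)-menthyl] fumarate
Product: 8 bis[(1R,2S,5R)-menthyl] (2S,3R,4R,5R)-2,5-bis[4-(benzyloxy)phenyl]tetrahydrofuran-3,4-dicarboxylate, via carbonyl ylide 7 (not isolated)
Conditions: 1,4-dicyanonaphthalene (cat.), hν (>300 nm, Pyrex), MeCN, rt, argon; separation of the two cis,trans diastereomers (SiO2, crystallisation)
Reagents that add atoms: none
Why: sensitised electron transfer opens the C–C bond of the electron-rich oxirane and back electron transfer gives the W-shaped carbonyl ylide 7, whose suprafacial 1,3-dipolar [3+2] cycloaddition to the fumarate sets C2 and C5 cis (both aryl groups exo on the ylide) and C3 and C4 trans (retention of the alkene geometry), while the menthyl esters turn the two mirror-image cores into separable diastereomers from which the (2S,3R,4R,5R) adduct is taken.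

Step 3
Reactants: 8 bis(menthyl) tetrahydrofuran-3,4-dicarboxylate
Product: 9 [(2S,3S,4S,5R)-2,5-bis[4-(benzyloxy)phenyl]tetrahydrofuran-3,4-diyl]dimethanol
Conditions: LiAlH4, THF, 0 °C to rt
Reagents that add atoms: none
Why: hydride reduction of both hindered esters to primary alcohols releases the auxiliary as menthol and touches no stereocenter.

Step 4
Reactants: 9 tetrahydrofuran-3,4-diyldimethanol
Product: 10 (2S,3R,4R,5R)-2,5-bis[4-(benzyloxy)phenyl]tetrahydrofuran-3,4-dicarbaldehyde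
Conditions: DMP, pyridine, CH2Cl2, 0 °C to rt; used crude at once
Reagents that add atoms: none
Why: Dess–Martin oxidation under buffered, non-basic conditions should give the dialdehyde without epimerising the α-stereocenters, and the trans relation of the two CH2OH groups rules out lactol formation.

Step 5
Reactants: 10 tetrahydrofuran-3,4-dicarbaldehyde
Product: 11 (2S,3S,4S,5R)-2,5-bis[4-(benzyloxy)phenyl]-3,4-bis(2,2-dibromoethenyl)tetrahydrofuran
Conditions: CBr4 (4 equiv), PPh3 (8 equiv), Et3N, CH2Cl2, 0 °C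
Reagents that add atoms: carbon tetrabromide (one molecule per aldehyde; two in all), BrC(Br)(Br)Br
Why: Ramirez dibromo-olefination (first stage of the Corey–Fuchs sequence) converts both aldehydes, with Et3N scavenging HBr so that neither the aldehyde α-centers nor the benzylic ethers meet acid.

Step 6
Reactants: 12 3,5-bis(benzyloxy)benzoic acid
Product: 14 3,5-bis(benzyloxy)-N-methoxy-N-methylbenzamide, via acyl imidazole 13 (not isolated)
Conditions: CDI, CH2Cl2, rt; then MeNH(OMe)·HCl, rt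
Reagents that add atoms: N,O-dimethylhydroxylamine hydrochloride, CNOC.Cl
Why: acyl transfer through the acyl imidazole gives the N-methoxy-N-methylamide, which stops organolithium addition at the ketone stage (Weinreb ketone synthesis).

Step 7
Reactants: 11 bis(2,2-dibromoethenyl)tetrahydrofuran; 14 3,5-bis(benzyloxy)-N-methoxy-N-methylbenzamide (2 equiv consumed; one per alkyne)
Product: 17 3,3'-[(2S,3S,4S,5R)-2,5-bis[4-(benzyloxy)phenyl]tetrahydrofuran-3,4-diyl]bis{1-[3,5-bis(benzyloxy)phenyl]prop-2-yn-1-one}, via dilithium bis-acetylide 15 (not isolated), via dilithium tetrahedral adduct 16 (not isolated)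
Conditions: n-BuLi (4.2 equiv), THF, −78 °C, 1 h; then 14 (2.4 equiv) in THF, −78 to −20 °C; AcOH quench at −78 °C
Reagents that add atoms: 3,5-bis(benzyloxy)-N-methoxy-N-methylbenzamide 14 (the second of the two molecules taken up), CON(C)C(=O)c1cc(OCc2ccccc2)cc(OCc2ccccc2)c1
Why: the second stage of the Corey–Fuchs reaction (bromine–lithium exchange, Fritsch–Buttenberg–Wiechell rearrangement, deprotonation) gives the bis-acetylide, each terminus of which is acylated by one molecule of 14 through a stable chelated adduct that releases the ynone only on the acidic quench, so that over-addition and amine conjugate addition are avoided and the propargylic stereocenters stay untouched.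

Step 8
Reactants: 17 tetrahydrofuran-3,4-diyl bis(aryl ynone); 18 1-methoxy-1,3-bis(trimethylsilyloxy)buta-1,3-diene (2 equiv consumed; one per ynone)
Product: 20 (2S,3S,4S,5R)-2,5-bis[4-(benzyloxy)phenyl]-3,4-bis{2-[3,5-bis(benzyloxy)benzoyl]-3,5-dihydroxyphenyl}tetrahydrofuran, via bis-cycloadduct 19 (not isolated)
Conditions: 18 (5 equiv), toluene, 80 °C; then PPTS (cat.), THF/H2O, rt
Reagents that add atoms: 1-methoxy-1,3-bis(trimethylsilyloxy)buta-1,3-diene 18 (the second of the two molecules taken up), C=C(O[Si](C)(C)C)/C=C(/OC)O[Si](C)(C)C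
Why: The electron-rich diene 18 and each electron-poor ynone of 17 combine in a concerted, asynchronous [4+2] cycloaddition in which the CH2 terminus of the diene (future C5) bonds to the ynone β-carbon (future C4) and the ketene-acetal carbon (future C7a) to the α-carbon (future C3a), giving the cyclohexa-1,4-diene 19. Loss of methanol from the acetal carbon and the CH2 group aromatises each ring, and mild hydrolysis of the two silyl ethers leaves hydroxyls on C6 and C7a with the aroyl group on C3a. The closest known reaction type is the Diels–Alder benzannulation of 1-alkoxy-1,3-bis(silyloxy)buta-1,3-dienes with alkynyl ketones and alkynoates to acylresorcinols and resorcylates. Each of the two benzene rings is closed by an intermolecular cycloaddition that forms both of its new σ-bonds in one event, not by cyclisation of a tethered chain. No stereocenter is formed in 20 (the acetal carbons of 19 vanish on aromatisation), and the four tetrahydrofuran centers survive because the medium is neutral, so the propargylic hydrogens on tetrahydrofuran C3 and C4 are never removed. The step needs regioselectivity and chemoselectivity for the alkyne over the ketone carbonyl: the first comes from the match of the nucleophilic diene terminus with the electrophilic β-carbon of the ynone, the second from the absence of any Lewis acid.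

Step 9
Reactants: 20 bis(2-aroyl-3,5-dihydroxyphenyl)tetrahydrofuran
Product: 21 (2S,3S,4S,5R)-2,5-bis[4-(benzyloxy)phenyl]-3,4-bis{5-(benzyloxy)-2-[3,5-bis(benzyloxy)benzoyl]-3-hydroxyphenyl}tetrahydrofuran
Conditions: BnBr (2.1 equiv), K2CO3, acetone, 45 °C
Reagents that add atoms: benzyl bromide (one molecule per arm; two in all), BrCc1ccccc1
Why: Williamson etherification is selective for the hydroxyl para to the ketone, because the ortho hydroxyl is held in a hydrogen bond to the carbonyl and is far less nucleophilic under weak base.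

Step 10
Reactants: 21 bis(2-aroyl-5-benzyloxy-3-hydroxyphenyl)tetrahydrofuran
Product: 22 (2S,3S,4S,5R)-2,5-bis[4-(benzyloxy)phenyl]-3,4-bis{5-(benzyloxy)-2-{[3,5-bis(benzyloxy)phenyl](hydroxy)methyl}-3-hydroxyphenyl}tetrahydrofuran
Conditions: NaBH4, THF/MeOH, 0 °C
Reagents that add atoms: none
Why: borohydride reduction of the diaryl ketones gives the o-hydroxybenzhydrols at low temperature, where further reduction through the quinone methide is slow; the new carbinol centers form as a mixture that is erased in step 13.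

Step 11
Reactants: 22 bis(o-hydroxybenzhydrol)
Product: 23 (2S,3S,4S,5R)-2,5-bis[4-(benzyloxy)phenyl]-3,4-bis{5-(benzyloxy)-2-{[3,5-bis(benzyloxy)phenyl](4-methylbenzenesulfonyl)methyl}-3-hydroxyphenyl}tetrahydrofuran
Conditions: p-TolSO2H (2.5 equiv), CH2Cl2, 0 °C to rt
Reagents that add atoms: p-toluenesulfinic acid (one molecule per arm; two in all), Cc1ccc(cc1)S(O)=O
Why: the doubly donor-stabilised benzhydryl cation forms with the weak sulfinic acid far more readily than the tetrahydrofuran C–O bonds ionise and is captured at sulfur (SN1 substitution), giving the usual base-triggered o-quinone methide precursor; the configuration at the sulfonyl carbons is irrelevant.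

Step 12
Reactants: 1 4-(benzyloxy)benzyl chloride; 24 (1R,4R,5R)-4,7,7-trimethyl-6-thiabicyclo[3.2.1]octane (isothiocineole)
Product: 25 (1R,4R,5R)-6-[4-(benzyloxy)benzyl]-4,7,7-trimethyl-6-thiabicyclo[3.2.1]octan-6-ium tetrafluoroborate
Conditions: NaBF4, MeCN, rt
Reagents that add atoms: sodium tetrafluoroborate, [Na+].F[B-](F)(F)F
Why: S-alkylation of the bicyclic sulfide by the reactive p-alkoxybenzyl chloride, driven by precipitation of NaCl, is expected to give one sulfonium diastereomer by attack through the less hindered lone pair.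

Step 13
Reactants: 23 bis(o-hydroxybenzhydryl sulfone); 25 chiral benzylsulfonium tetrafluoroborate (2 equiv consumed; one per arm)
Product: 28 (2S,3S,4S,5R)-2,5-bis[4-(benzyloxy)phenyl]-3,4-bis{(2S,3S)-6-(benzyloxy)-2-[4-(benzyloxy)phenyl]-3-[3,5-bis(benzyloxy)phenyl]-2,3-dihydro-1-benzofuran-4-yl}tetrahydrofuran, via chiral sulfonium ylide 26 (not isolated), via bis(o-quinone methide) 27 (not isolated)
Conditions: 25 (2.4 equiv), Cs2CO3 (5 equiv), MeCN/CH2Cl2, −20 °C to rt
Reagents that add atoms: sulfonium tetrafluoroborate 25 (the second of the two molecules taken up), C[C@@H]1CC[C@@H]2C[C@H]1[S+](Cc1ccc(OCc3ccccc3)cc1)C2(C)C.F[B-](F)(F)F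
Why: Proposed new method: Cs2CO3 expels p-toluenesulfinate from each phenoxide to give the o-quinone methide 27, the chiral benzylide 26 adds through its exposed face to the exocyclic carbon (future C3), and the phenoxide then displaces the sulfide at the benzylic carbon (future C2) with inversion in a 5-exo-tet closure, so that the ylide face fixes C2 as S and the anti addition that keeps the two aryl groups apart makes each ring trans and hence C3 S, overriding the bias of the tetrahydrofuran; the closest known reaction types are the sulfur-ylide [4+1] annulation of o-quinone methides to trans-2,3-dihydrobenzofurans and the asymmetric epoxidation and cyclopropanation with benzylides of chiral sulfides.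

Step 14
Reactants: 28 deca-O-benzyl ether of the target
Product: 29 (2S,3S,4S,5R)-2,5-bis(4-hydroxyphenyl)-3,4-bis[(2S,3S)-3-(3,5-dihydroxyphenyl)-6-hydroxy-2-(4-hydroxyphenyl)-2,3-dihydro-1-benzofuran-4-yl]tetrahydrofuran (CNP0270490.1)
Conditions: H2 (1 atm), 10% Pd/C, EtOAc/MeOH, rt
Reagents that add atoms: none
Why: hydrogenolysis of the ten primary benzyl aryl ethers should be much faster than cleavage of the secondary, ring-bound benzylic C–O bonds, and the neutral medium avoids the acid that would ionise C2 and C5 of the tetrahydrofuran and C2 of the dihydrobenzofurans, so all eight stereocenters are kept.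

Compound list
1 | 4-(benzyloxy)benzyl chloride | ClCc1ccc(OCc2ccccc2)cc1 | starting material
2 | 4-(benzyloxy)benzaldehyde | O=Cc1ccc(OCc2ccccc2)cc1 | starting material
3 | 1-[4-(benzyloxy)benzyl]tetrahydrothiophenium chloride (not isolated) | [Cl-].c1ccccc1COc1ccc(C[S+]2CCCC2)cc1 | intermediate
4 | ylide of 3, [4-(benzyloxy)phenyl](tetrahydrothiophenium-1-yl)methanide (not isolated) | c1ccccc1COc1ccc([CH-][S+]2CCCC2)cc1 | intermediate
5 | trans-2,3-bis[4-(benzyloxy)phenyl]oxirane (racemic; one enantiomer drawn) | c1ccccc1COc1ccc(cc1)[C@@H]1O[C@H]1c1ccc(OCc2ccccc2)cc1 | intermediate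
6 | bis[(1R,2S,5R)-menthyl] (E)-but-2-enedioate (dimenthyl fumarate) | CC(C)[C@@H]1CC[C@@H](C)C[C@H]1OC(=O)/C=C/C(=O)O[C@@H]1C[C@H](C)CC[C@H]1C(C)C | starting material
7 | carbonyl ylide from 5, bis[4-(benzyloxy)phenyl]-substituted C–O–C ylide (W-shaped; not isolated) | [CH-](c1ccc(OCc2ccccc2)cc1)[O+]=Cc1ccc(OCc2ccccc2)cc1 | intermediate
8 | bis[(1R,2S,5R)-menthyl] (2S,3R,4R,5R)-2,5-bis[4-(benzyloxy)phenyl]tetrahydrofuran-3,4-dicarboxylate (2,5-cis; 3,4-trans) | O1[C@H](c2ccc(OCc3ccccc3)cc2)[C@H](C(=O)O[C@@H]2C[C@H](C)CC[C@H]2C(C)C)[C@@H](C(=O)O[C@@H]2C[C@H](C)CC[C@H]2C(C)C)[C@@H]1c1ccc(OCc2ccccc2)cc1 | intermediate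
9 | [(2S,3S,4S,5R)-2,5-bis[4-(benzyloxy)phenyl]tetrahydrofuran-3,4-diyl]dimethanol | O1[C@H](c2ccc(OCc3ccccc3)cc2)[C@H](CO)[C@@H](CO)[C@@H]1c1ccc(OCc2ccccc2)cc1 | intermediate
10 | (2S,3R,4R,5R)-2,5-bis[4-(benzyloxy)phenyl]tetrahydrofuran-3,4-dicarbaldehyde | O1[C@H](c2ccc(OCc3ccccc3)cc2)[C@H](C=O)[C@@H](C=O)[C@@H]1c1ccc(OCc2ccccc2)cc1 | intermediate
11 | (2S,3S,4S,5R)-2,5-bis[4-(benzyloxy)phenyl]-3,4-bis(2,2-dibromoethenyl)tetrahydrofuran | O1[C@H](c2ccc(OCc3ccccc3)cc2)[C@H](C=C(Br)Br)[C@@H](C=C(Br)Br)[C@@H]1c1ccc(OCc2ccccc2)cc1 | intermediate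
12 | 3,5-bis(benzyloxy)benzoic acid | OC(=O)c1cc(OCc2ccccc2)cc(OCc2ccccc2)c1 | starting material
13 | [3,5-bis(benzyloxy)phenyl](imidazol-1-yl)methanone (not isolated) | O=C(n1ccnc1)c1cc(OCc2ccccc2)cc(OCc2ccccc2)c1 | intermediate
14 | 3,5-bis(benzyloxy)-N-methoxy-N-methylbenzamide | CON(C)C(=O)c1cc(OCc2ccccc2)cc(OCc2ccccc2)c1 | intermediate
15 | dilithium bis-acetylide of (2S,3S,4S,5R)-2,5-bis[4-(benzyloxy)phenyl]-3,4-diethynyltetrahydrofuran (not isolated) | O1[C@H](c2ccc(OCc3ccccc3)cc2)[C@H](C#C[Li])[C@@H](C#C[Li])[C@@H]1c1ccc(OCc2ccccc2)cc1 | intermediate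
16 | dilithium bis-alkoxide adduct of 15 with two molecules of 14 (carbinolamine carbons: mixture; not isolated) | O1[C@H](c2ccc(OCc3ccccc3)cc2)[C@H](C#CC(O[Li])(N(C)OC)c2cc(OCc3ccccc3)cc(OCc3ccccc3)c2)[C@@H](C#CC(O[Li])(N(C)OC)c2cc(OCc3ccccc3)cc(OCc3ccccc3)c2)[C@@H]1c1ccc(OCc2ccccc2)cc1 | intermediate
17 | 3,3'-[(2S,3S,4S,5R)-2,5-bis[4-(benzyloxy)phenyl]tetrahydrofuran-3,4-diyl]bis{1-[3,5-bis(benzyloxy)phenyl]prop-2-yn-1-one} | O1[C@H](c2ccc(OCc3ccccc3)cc2)[C@H](C#CC(=O)c2cc(OCc3ccccc3)cc(OCc3ccccc3)c2)[C@@H](C#CC(=O)c2cc(OCc3ccccc3)cc(OCc3ccccc3)c2)[C@@H]1c1ccc(OCc2ccccc2)cc1 | intermediate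
18 | 1-methoxy-1,3-bis(trimethylsilyloxy)buta-1,3-diene | C=C(O[Si](C)(C)C)/C=C(/OC)O[Si](C)(C)C | starting material
19 | bis-cycloadduct: tetrahydrofuran of 17 bearing on C3 and C4 a 2-[3,5-bis(benzyloxy)benzoyl]-3-methoxy-3,5-bis(trimethylsilyloxy)cyclohexa-1,4-dien-1-yl group (acetal carbons: mixture; not isolated) | O1[C@H](c2ccc(OCc3ccccc3)cc2)[C@H](C2=C(C(=O)c3cc(OCc4ccccc4)cc(OCc4ccccc4)c3)C(OC)(O[Si](C)(C)C)C=C(O[Si](C)(C)C)C2)[C@@H](C2=C(C(=O)c3cc(OCc4ccccc4)cc(OCc4ccccc4)c3)C(OC)(O[Si](C)(C)C)C=C(O[Si](C)(C)C)C2)[C@@H]1c1ccc(OCc2ccccc2)cc1 | intermediate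
20 | (2S,3S,4S,5R)-2,5-bis[4-(benzyloxy)phenyl]-3,4-bis{2-[3,5-bis(benzyloxy)benzoyl]-3,5-dihydroxyphenyl}tetrahydrofuran | O1[C@H](c2ccc(OCc3ccccc3)cc2)[C@H](c2cc(O)cc(O)c2C(=O)c2cc(OCc3ccccc3)cc(OCc3ccccc3)c2)[C@@H](c2cc(O)cc(O)c2C(=O)c2cc(OCc3ccccc3)cc(OCc3ccccc3)c2)[C@@H]1c1ccc(OCc2ccccc2)cc1 | intermediate
21 | (2S,3S,4S,5R)-2,5-bis[4-(benzyloxy)phenyl]-3,4-bis{5-(benzyloxy)-2-[3,5-bis(benzyloxy)benzoyl]-3-hydroxyphenyl}tetrahydrofuran | O1[C@H](c2ccc(OCc3ccccc3)cc2)[C@H](c2cc(OCc3ccccc3)cc(O)c2C(=O)c2cc(OCc3ccccc3)cc(OCc3ccccc3)c2)[C@@H](c2cc(OCc3ccccc3)cc(O)c2C(=O)c2cc(OCc3ccccc3)cc(OCc3ccccc3)c2)[C@@H]1c1ccc(OCc2ccccc2)cc1 | intermediate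
22 | (2S,3S,4S,5R)-2,5-bis[4-(benzyloxy)phenyl]-3,4-bis{5-(benzyloxy)-2-{[3,5-bis(benzyloxy)phenyl](hydroxy)methyl}-3-hydroxyphenyl}tetrahydrofuran (carbinol carbons: mixture) | O1[C@H](c2ccc(OCc3ccccc3)cc2)[C@H](c2cc(OCc3ccccc3)cc(O)c2C(O)c2cc(OCc3ccccc3)cc(OCc3ccccc3)c2)[C@@H](c2cc(OCc3ccccc3)cc(O)c2C(O)c2cc(OCc3ccccc3)cc(OCc3ccccc3)c2)[C@@H]1c1ccc(OCc2ccccc2)cc1 | intermediate
23 | (2S,3S,4S,5R)-2,5-bis[4-(benzyloxy)phenyl]-3,4-bis{5-(benzyloxy)-2-{[3,5-bis(benzyloxy)phenyl](4-methylbenzenesulfonyl)methyl}-3-hydroxyphenyl}tetrahydrofuran (sulfonyl-bearing carbons: mixture) | O1[C@H](c2ccc(OCc3ccccc3)cc2)[C@H](c2cc(OCc3ccccc3)cc(O)c2C(c2cc(OCc3ccccc3)cc(OCc3ccccc3)c2)S(=O)(=O)c2ccc(C)cc2)[C@@H](c2cc(OCc3ccccc3)cc(O)c2C(c2cc(OCc3ccccc3)cc(OCc3ccccc3)c2)S(=O)(=O)c2ccc(C)cc2)[C@@H]1c1ccc(OCc2ccccc2)cc1 | intermediate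
24 | (1R,4R,5R)-4,7,7-trimethyl-6-thiabicyclo[3.2.1]octane (isothiocineole) | C[C@@H]1CC[C@@H]2C[C@H]1SC2(C)C | starting material
25 | (1R,4R,5R)-6-[4-(benzyloxy)benzyl]-4,7,7-trimethyl-6-thiabicyclo[3.2.1]octan-6-ium tetrafluoroborate (one diastereomer at sulfur expected; sulfur configuration not assigned, it is lost in step 13) | C[C@@H]1CC[C@@H]2C[C@H]1[S+](Cc1ccc(OCc3ccccc3)cc1)C2(C)C.F[B-](F)(F)F | intermediate
26 | ylide of 25, [4-(benzyloxy)phenyl]methanide on the sulfonium sulfur (not isolated) | C[C@@H]1CC[C@@H]2C[C@H]1[S+]([CH-]c1ccc(OCc3ccccc3)cc1)C2(C)C | intermediate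
27 | bis(o-quinone methide): tetrahydrofuran of 23 bearing on C3 and C4 a 3-(benzyloxy)-6-[3,5-bis(benzyloxy)benzylidene]-5-oxocyclohexa-1,3-dien-1-yl group (exocyclic alkene geometry unassigned; not isolated) | O1[C@H](c2ccc(OCc3ccccc3)cc2)[C@H](C2=CC(OCc3ccccc3)=CC(=O)C2=Cc2cc(OCc3ccccc3)cc(OCc3ccccc3)c2)[C@@H](C2=CC(OCc3ccccc3)=CC(=O)C2=Cc2cc(OCc3ccccc3)cc(OCc3ccccc3)c2)[C@@H]1c1ccc(OCc2ccccc2)cc1 | intermediate
28 | (2S,3S,4S,5R)-2,5-bis[4-(benzyloxy)phenyl]-3,4-bis{(2S,3S)-6-(benzyloxy)-2-[4-(benzyloxy)phenyl]-3-[3,5-bis(benzyloxy)phenyl]-2,3-dihydro-1-benzofuran-4-yl}tetrahydrofuran (deca-O-benzyl ether of the target; both dihydrobenzofurans trans) | c7ccccc7COc1ccc([C@H]2Oc3cc(OCc7ccccc7)cc([C@@H]4[C@@H](c5cc(OCc7ccccc7)cc6c5[C@H](c5cc(OCc7ccccc7)cc(OCc7ccccc7)c5)[C@@H](c5ccc(OCc7ccccc7)cc5)O6)[C@H](c5ccc(OCc7ccccc7)cc5)O[C@@H]4c4ccc(OCc7ccccc7)cc4)c3[C@@H]2c2cc(OCc7ccccc7)cc(OCc7ccccc7)c2)cc1 | intermediate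
29 | (2S,3S,4S,5R)-2,5-bis(4-hydroxyphenyl)-3,4-bis[(2S,3S)-3-(3,5-dihydroxyphenyl)-6-hydroxy-2-(4-hydroxyphenyl)-2,3-dihydro-1-benzofuran-4-yl]tetrahydrofuran (CNP0270490.1) | Oc1ccc([C@H]2Oc3cc(O)cc([C@@H]4[C@@H](c5cc(O)cc6c5[C@H](c5cc(O)cc(O)c5)[C@@H](c5ccc(O)cc5)O6)[C@H](c5ccc(O)cc5)O[C@@H]4c4ccc(O)cc4)c3[C@@H]2c2cc(O)cc(O)c2)cc1 | target

Total step count: 14.
Longest linear sequence: 12 steps (steps 1, 2, 3, 4, 5, 7, 8, 9, 10, 11, 13, 14); steps 6 and 12 are side branches.

Steps most likely to fail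

Step 13. The bulky chiral ylide may add too slowly to the congested exocyclic carbon of the quinone methide, so that sigmatropic rearrangement of the ylide or addition with poor facial discrimination against the bias of the tetrahydrofuran takes over. The fallback sets out from 23 and comes back at 28. Compound 1 is treated with tetrahydrothiophene and NaBF4 in MeCN to give 1-[4-(benzyloxy)benzyl]tetrahydrothiophenium tetrafluoroborate F1. This small achiral salt and Cs2CO3 are used with 23 in the sulfur-ylide [4+1] annulation of o-quinone methides, which is the reaction type established for stabilised ylides and runs here through ylide 4 and quinone methide 27. Stereocontrol then passes from the reagent to the substrate plus separation: because the core is a single enantiomer, the trans,trans products are diastereomers, they are separated by preparative HPLC, and the (2S,3S),(2S,3S) isomer, assigned by NOE and X-ray analysis, is 28.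

Step 8. Ring closure may stop after the first C–C bond and leave open-chain Michael adducts, the diene may attack the ketone carbonyl, or the second cycloaddition may stall beside the newly formed, crowded ring. The fallback sets out from 11 and comes back at 22. n-BuLi followed by methyl chloroformate converts 11, through 15, into dimethyl 3,3'-[(2S,3S,4S,5R)-2,5-bis[4-(benzyloxy)phenyl]tetrahydrofuran-3,4-diyl]bis(prop-2-ynoate) F2, a dienophile of the kind most often used with 18 and free of a ketone carbonyl. Heating with 18 gives the bis-cycloadduct of the alkynoate F3, and mild hydrolysis gives the bis(methyl 2,4-dihydroxybenzoate) F4. Para-selective benzylation (BnBr, K2CO3) gives the bis(methyl 4-benzyloxy-2-hydroxybenzoate) F5, LiAlH4 the bis(salicyl alcohol) F6, and MnO2 the bis(salicylaldehyde) F7. Excess 3,5-bis(benzyloxy)phenylmagnesium bromide F8, made from 1,3-bis(benzyloxy)-5-bromobenzene and Mg, adds to both aldehydes and gives 22 directly; the same two ring bonds are still made by cycloaddition, and 17, 20 and 21 are bypassed.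

Step 2. Facial selectivity may be low while the two menthyl diastereomers co-elute, or isomerisation of the ylide may erode the 2,5-cis geometry. The fallback sets out from 5 and comes back at 9. Compound 5 and dimethyl fumarate under the same sensitised conditions give racemic dimethyl 2,5-cis-3,4-trans-2,5-bis[4-(benzyloxy)phenyl]tetrahydrofuran-3,4-dicarboxylate F9, and LiAlH4 gives the racemic diol F10. This diol is resolved by preparative supercritical-fluid chromatography on a chiral stationary phase, and the (2S,3S,4S,5R) enantiomer is 9.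

Further compounds
F1 | step 13 | 1-[4-(benzyloxy)benzyl]tetrahydrothiophenium tetrafluoroborate | c1ccccc1COc1ccc(C[S+]2CCCC2)cc1.F[B-](F)(F)F
F2 | step 8 | dimethyl 3,3'-[(2S,3S,4S,5R)-2,5-bis[4-(benzyloxy)phenyl]tetrahydrofuran-3,4-diyl]bis(prop-2-ynoate) | O1[C@H](c2ccc(OCc3ccccc3)cc2)[C@H](C#CC(=O)OC)[C@@H](C#CC(=O)OC)[C@@H]1c1ccc(OCc2ccccc2)cc1
F3 | step 8 | bis-cycloadduct of F2 with 18, two 3-methoxy-2-(methoxycarbonyl)-3,5-bis(trimethylsilyloxy)cyclohexa-1,4-dien-1-yl groups on C3 and C4 (acetal carbons: mixture; not isolated) | O1[C@H](c2ccc(OCc3ccccc3)cc2)[C@H](C2=C(C(=O)OC)C(OC)(O[Si](C)(C)C)C=C(O[Si](C)(C)C)C2)[C@@H](C2=C(C(=O)OC)C(OC)(O[Si](C)(C)C)C=C(O[Si](C)(C)C)C2)[C@@H]1c1ccc(OCc2ccccc2)cc1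
F4 | step 8 | (2S,3S,4S,5R)-2,5-bis[4-(benzyloxy)phenyl]-3,4-bis[3,5-dihydroxy-2-(methoxycarbonyl)phenyl]tetrahydrofuran | O1[C@H](c2ccc(OCc3ccccc3)cc2)[C@H](c2cc(O)cc(O)c2C(=O)OC)[C@@H](c2cc(O)cc(O)c2C(=O)OC)[C@@H]1c1ccc(OCc2ccccc2)cc1
F5 | step 8 | (2S,3S,4S,5R)-2,5-bis[4-(benzyloxy)phenyl]-3,4-bis[5-(benzyloxy)-3-hydroxy-2-(methoxycarbonyl)phenyl]tetrahydrofuran | O1[C@H](c2ccc(OCc3ccccc3)cc2)[C@H](c2cc(OCc3ccccc3)cc(O)c2C(=O)OC)[C@@H](c2cc(OCc3ccccc3)cc(O)c2C(=O)OC)[C@@H]1c1ccc(OCc2ccccc2)cc1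
F6 | step 8 | (2S,3S,4S,5R)-2,5-bis[4-(benzyloxy)phenyl]-3,4-bis[5-(benzyloxy)-3-hydroxy-2-(hydroxymethyl)phenyl]tetrahydrofuran | O1[C@H](c2ccc(OCc3ccccc3)cc2)[C@H](c2cc(OCc3ccccc3)cc(O)c2CO)[C@@H](c2cc(OCc3ccccc3)cc(O)c2CO)[C@@H]1c1ccc(OCc2ccccc2)cc1
F7 | step 8 | (2S,3S,4S,5R)-2,5-bis[4-(benzyloxy)phenyl]-3,4-bis[5-(benzyloxy)-2-formyl-3-hydroxyphenyl]tetrahydrofuran | O1[C@H](c2ccc(OCc3ccccc3)cc2)[C@H](c2cc(OCc3ccccc3)cc(O)c2C=O)[C@@H](c2cc(OCc3ccccc3)cc(O)c2C=O)[C@@H]1c1ccc(OCc2ccccc2)cc1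
F8 | step 8 | 3,5-bis(benzyloxy)phenylmagnesium bromide | Br[Mg]c1cc(OCc2ccccc2)cc(OCc2ccccc2)c1
F9 | step 2 | racemic dimethyl (2RS,3SR,4SR,5SR)-2,5-bis[4-(benzyloxy)phenyl]tetrahydrofuran-3,4-dicarboxylate (one enantiomer drawn) | O1[C@H](c2ccc(OCc3ccccc3)cc2)[C@H](C(=O)OC)[C@@H](C(=O)OC)[C@@H]1c1ccc(OCc2ccccc2)cc1
F10 | step 2 | racemic [(2RS,3RS,4RS,5SR)-2,5-bis[4-(benzyloxy)phenyl]tetrahydrofuran-3,4-diyl]dimethanol (one enantiomer drawn; this enantiomer is 9) | O1[C@H](c2ccc(OCc3ccccc3)cc2)[C@H](CO)[C@@H](CO)[C@@H]1c1ccc(OCc2ccccc2)cc1
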